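**Retrosynthetic overview**
- The benzyl ester C–O bond is made last, from octacosanoic acid and benzyl alcohol, so the ester never meets hydroxide or hydrazine.
- Octacosanoic acid comes from 7-oxooctacosanoic acid by deoxygenation of the ketone left over from the C–C bond formation.
- 7-Oxooctacosanoic acid comes from 2-docosanoylcyclohexanone by retro-Claisen ring opening. The six ring carbons become C1–C6 of the chain.
- The key C6–C7 bond comes from an intermolecular crossed Claisen condensation of cyclohexanone (C6) with an activated ester of docosanoic acid (C22). C22 + C6 = C28.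
- No ring is formed. The phenyl ring is bought with benzyl alcohol, and the cyclohexanone ring is bought and then opened.

Assumption: the target has no stereocentre and no stereogenic double bond, so it is one achiral compound and no stereocontrol is needed.

**Step 1**
Reactants: 1 docosanoic acid (behenic acid)
Product: 2 pentafluorophenyl docosanoate
Conditions: C6F5OH (1.1 equiv), DCC (1.1 equiv), DMAP (5 mol %), CH2Cl2–THF 4:1, 0 °C to rt, 12 h; filter, short SiO2 plug
Reagents that add atoms: pentafluorophenol, Oc1c(F)c(F)c(F)c(F)c1F
Why: In this Steglich-type carbodiimide esterification DCC activates the acid and DMAP relays the acyl group to the acidic phenol, giving a silica-stable active ester that, unlike 1, dissolves freely in CH2Cl2 at room temperature, and no stereocentre is formed.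

**Step 2**
Reactants: 2 pentafluorophenyl docosanoate; 3 cyclohexanone
Product: 5 2-docosanoylcyclohexan-1-one, via bromomagnesium cyclohex-1-en-1-olate 4 (not isolated)
Conditions: 3 (2.0 equiv), MgBr2·OEt2 (2.5 equiv), iPr2NEt (3.0 equiv), CH2Cl2, rt, 6–12 h; 1 M HCl, then NaHCO3 wash; chromatography or crystallisation
Reagents that add atoms: none
Why: In this crossed Claisen condensation under soft enolisation, magnesium-bound 3 is deprotonated by the amine to enolate 4, which is C-acylated by active ester 2, and the product is held as a magnesium β-diketonate chelate that drives the equilibrium and suppresses O-acylation and double acylation; the new C2 stereocentre is racemic and enolisable and is erased in step 3.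

**Step 3**
Reactants: 5 2-docosanoylcyclohexan-1-one
Product: 6 7-oxooctacosanoic acid
Conditions: NaOH (3 equiv), EtOH–H2O 9:1, reflux, 2 h; then 2 M HCl, 60 °C; recrystallise from EtOAc
Reagents that add atoms: sodium hydroxide, [Na+].[OH-]
Why: In this retro-Claisen (hydrolytic β-diketone) cleavage, hydroxide adds preferentially to the ring carbonyl, which like all cyclohexanones gains from the sp2-to-sp3 change, the C1–C2 bond breaks to expel the stabilised ketone enolate, and irreversible carboxylate formation pulls the ring opening through to the linear C28 keto acid with no stereocentre left.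

**Step 4**
Reactants: 6 7-oxooctacosanoic acid
Product: 8 octacosanoic acid, via 7-hydrazinylideneoctacosanoic acid 7 (not isolated)
Conditions: N2H4·H2O (5 equiv), KOH (4 equiv, present from the start), triethanolamine, 130 °C, 3 h; distil off H2O/N2H4 to 195 °C, 5 h; pour into hot 6 M HCl; recrystallise from toluene
Reagents that add atoms: none
Why: In this Wolff–Kishner reduction (Huang-Minlon form), hydrazone 7 loses N2 under hot KOH to leave a CH2 group, the carboxylate is inert to the conditions, and there is no other functional group or stereocentre to harm.

**Step 5**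
Reactants: 8 octacosanoic acid; 9 benzyl alcohol
Product: 10 benzyl octacosanoate
Conditions: 9 (3 equiv), p-TsOH·H2O (5 mol %), toluene, Dean–Stark reflux, 6 h; NaHCO3 wash; recrystallise from acetone
Reagents that add atoms: none
Why: This Fischer esterification is driven to completion by azeotropic removal of water, hot toluene dissolves the waxy acid, the saturated chain is inert, and placing the step last keeps the benzyl ester away from hydroxide and hydrazine.

**Compound list**
1 | docosanoic acid (behenic acid) | CCCCCCCCCCCCCCCCCCCCCC(=O)O | starting material
2 | pentafluorophenyl docosanoate | CCCCCCCCCCCCCCCCCCCCCC(=O)Oc1c(F)c(F)c(F)c(F)c1F | intermediate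
3 | cyclohexanone | O=C1CCCCC1 | starting material
4 | bromomagnesium cyclohex-1-en-1-olate | Br[Mg]OC1=CCCCC1 | intermediate (not isolated)
5 | 2-docosanoylcyclohexan-1-one (racemic, labile C2, largely enolised) | CCCCCCCCCCCCCCCCCCCCCC(=O)C1CCCCC1=O | intermediate
6 | 7-oxooctacosanoic acid | CCCCCCCCCCCCCCCCCCCCCC(=O)CCCCCC(=O)O | intermediate
7 | 7-hydrazinylideneoctacosanoic acid (E/Z mixture, present as its potassium salt) | CCCCCCCCCCCCCCCCCCCCCC(=NN)CCCCCC(=O)O | intermediate (not isolated)
8 | octacosanoic acid (montanic acid) | CCCCCCCCCCCCCCCCCCCCCCCCCCCC(=O)O | intermediate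
9 | benzyl alcohol | OCc1ccccc1 | starting material
10 | benzyl octacosanoate (achiral) | CCCCCCCCCCCCCCCCCCCCCCCCCCCC(=O)OCc1ccccc1 | target

**Totals**
Total step count: 5
Longest linear sequence: 5

**Steps most likely to fail**

Step 2 (Claisen condensation). The risks are slow or incomplete C-acylation and competing enolisation of the long-chain active ester. The fallback sets out from 1 and 3 and comes back at 5.
- Acid 1 is converted with SOCl2 (cat. DMF, toluene, 70 °C) into docosanoyl chloride F1.
- Ketone 3 is condensed with morpholine (cat. p-TsOH, toluene, Dean–Stark) to 4-(cyclohex-1-en-1-yl)morpholine F2.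
- F1 is added to F2 and Et3N in CHCl3 at 35 °C (Stork–Hünig enamine acylation). This gives the vinylogous amide 1-[2-(morpholin-4-yl)cyclohex-1-en-1-yl]docosan-1-one F3.
- F3 is hydrolysed with 6 M HCl at reflux to 5.

Step 3 (retro-Claisen ring opening). Attack at the exocyclic carbonyl would return docosanoate and cyclohexanone, and the C22 acid is tedious to remove from 6. The fallback sets out from 1 and comes back at 6.
- Acid 1 is esterified (MeOH, cat. H2SO4, reflux) to methyl docosanoate F4.
- F4 undergoes a titanium-mediated crossed Claisen condensation with commercial ethyl 7-chloro-7-oxoheptanoate (CCOC(=O)CCCCCC(=O)Cl). The conditions are TiCl4, Bu3N and N-methylimidazole in dilute CH2Cl2, −45 °C to 0 °C.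
- The product is the open-chain β-keto diester 9-ethyl 1-methyl 2-icosyl-3-oxononanedioate F5.
- Heating F5 in AcOH–conc. HCl–H2O at reflux hydrolyses both esters and removes only the carboxyl next to the ketone. This delivers 6 with no regiochemical ambiguity.

Step 4 (Wolff–Kishner reduction). The risks are foaming soaps, azine formation and incomplete reduction of a poorly soluble salt. The fallback sets out from 6 and comes back at 8.
- Keto acid 6 is treated with ethane-1,2-dithiol and BF3·OEt2 (CH2Cl2, rt). This gives the thioketal 6-(2-henicosyl-1,3-dithiolan-2-yl)hexanoic acid F6.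
- F6 is desulfurised with Raney Ni (W-2 grade, EtOH, reflux; dilute HCl work-up) in a Mozingo reduction to 8.

**Further compounds**
F1 | step 2 | docosanoyl chloride | CCCCCCCCCCCCCCCCCCCCCC(=O)Cl
F2 | step 2 | 4-(cyclohex-1-en-1-yl)morpholine | C1=C(CCCC1)N1CCOCC1
F3 | step 2 | 1-[2-(morpholin-4-yl)cyclohex-1-en-1-yl]docosan-1-one | CCCCCCCCCCCCCCCCCCCCCC(=O)C1=C(CCCC1)N1CCOCC1
F4 | step 3 | methyl docosanoate | CCCCCCCCCCCCCCCCCCCCCC(=O)OC
F5 | step 3 | 9-ethyl 1-methyl 2-icosyl-3-oxononanedioate (racemic) | CCCCCCCCCCCCCCCCCCCCC(C(=O)OC)C(=O)CCCCCC(=O)OCC
F6 | step 4 | 6-(2-henicosyl-1,3-dithiolan-2-yl)hexanoic acid | CCCCCCCCCCCCCCCCCCCCCC1(CCCCCC(=O)O)SCCS1
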